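**Plan**

- Locants: oxolane ring O1, C2 (3,4-dimethoxyphenyl), C3 (C9H2OH), C4 (aroyl carbon C7'), C5. The chain aryl–C2–C3–C9 is a cinnamaldehyde skeleton and O1–C5–C4 is an α-hydroxy ketone skeleton, so the ring can be assembled from an enal and a ketol.
- Retrosynthesis: the ring is cut at O1–C2 and C3–C4, after restoring C3=C4, C9 as CHO and C7' as a 1,3-dithiane. The ketol is cut at C4–C7' into a 2-aryl-1,3-dithiane anion and silyl-protected glycolaldehyde.
- Forward: the dithiane anion adds to the aldehyde (C7'–C4), and oxidation and desilylation give the ketol. One amine-catalysed oxa-Michael/aldol condensation then closes the only ring as a 2,5-dihydrofuran. CHO reduction, silylation, thioketal hydrolysis, conjugate reduction with C4 equilibration, and desilylation finish the route.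
- Stereochemistry: C2 comes from the chiral amine catalyst. C3 comes from hydride addition to the enone anti to the C2 aryl group, which leaves CH2O cis to the aryl group. C4 comes from base equilibration to the isomer with the aroyl group trans to CH2O.

Key step: step 5

Assumption: the face selectivity of step 5 is assigned with the usual shielding model for diarylprolinol silyl ether iminium ions (attack on the E, s-trans iminium ion from the face away from the CPh2OSiMe3 group); on that basis the (R)-catalyst is chosen to give (2S)-12.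

Remark: C2 is (S) in 12–15 and (R) in 10, 11 and 16–18 only because the CIP rank of C3 relative to the aryl group changes with its substitution; the spatial arrangement at C2 is the same throughout. Compounds 4 and 9 are purchased.

**Route**

Step 1
Reactants: 1 3,4,5-trimethoxybenzaldehyde; 2 propane-1,3-dithiol
Product: 3 2-(3,4,5-trimethoxyphenyl)-1,3-dithiane
Conditions: BF3·OEt2 (cat.), CH2Cl2, 0 °C to rt
Reagents that add atoms: none
Why: Lewis acid-catalysed dithioacetalisation of an aromatic aldehyde with a 1,3-dithiol is a standard condensation driven by loss of water.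

Step 2
Reactants: 3 2-(3,4,5-trimethoxyphenyl)-1,3-dithiane; 4 (tert-butyldimethylsilyloxy)acetaldehyde
Product: 6 2-[(tert-butyldimethylsilyl)oxy]-1-[2-(3,4,5-trimethoxyphenyl)-1,3-dithian-2-yl]ethan-1-ol (racemic), via 2-lithio-2-(3,4,5-trimethoxyphenyl)-1,3-dithiane 5 (not isolated)
Conditions: n-BuLi, THF, −78 to −20 °C; 4, −78 °C; then H2O
Reagents that add atoms: n-butyllithium, [Li]CCCC (supplies the lithium of 5; none of its atoms remain in 6)
Why: Corey–Seebach umpolung, in which the aryl-stabilised 2-lithio-1,3-dithiane adds 1,2 to the unhindered aldehyde and joins C7' to C4 (the carbinol centre is racemic and is oxidised in step 3).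

Step 3
Reactants: 6 2-[(tert-butyldimethylsilyl)oxy]-1-[2-(3,4,5-trimethoxyphenyl)-1,3-dithian-2-yl]ethan-1-ol
Product: 7 2-[(tert-butyldimethylsilyl)oxy]-1-[2-(3,4,5-trimethoxyphenyl)-1,3-dithian-2-yl]ethan-1-one
Conditions: DMSO, (COCl)2, CH2Cl2, −78 °C; Et3N, −78 to 0 °C
Reagents that add atoms: none
Why: Swern oxidation converts the hindered secondary carbinol to the ketone under conditions that leave the thioacetal sulfur atoms and the silyl ether untouched.

Step 4
Reactants: 7 2-[(tert-butyldimethylsilyl)oxy]-1-[2-(3,4,5-trimethoxyphenyl)-1,3-dithian-2-yl]ethan-1-one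
Product: 8 2-hydroxy-1-[2-(3,4,5-trimethoxyphenyl)-1,3-dithian-2-yl]ethan-1-one
Conditions: HF·pyridine, THF, 0 °C to rt
Reagents that add atoms: none
Why: Fluoride-mediated desilylation of a primary TBS ether under mildly acidic conditions frees the hydroxyl without affecting the thioketal or isomerising the α-ketol.

Step 5
Reactants: 8 2-hydroxy-1-[2-(3,4,5-trimethoxyphenyl)-1,3-dithian-2-yl]ethan-1-one; 9 (E)-3-(3,4-dimethoxyphenyl)prop-2-enal
Product: 12 (2S)-2-(3,4-dimethoxyphenyl)-4-[2-(3,4,5-trimethoxyphenyl)-1,3-dithian-2-yl]-2,5-dihydrofuran-3-carbaldehyde, via oxa-Michael adduct 10 (not isolated), via aldol adduct 11 (not isolated)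
Conditions: (R)-2-[diphenyl(trimethylsilyloxy)methyl]pyrrolidine (20 mol %), 2-nitrobenzoic acid (20 mol %), toluene, rt
Reagents that add atoms: none
Why: Proposed new method: the catalyst and 9 form an E, s-trans iminium ion, the primary hydroxyl of 8 adds reversibly to C2 (enamine of 10), the enamine carbon C3 attacks the ketone carbon C4 (iminium ion of 11), and loss of water through the enamine followed by hydrolysis releases the conjugated enal 12 and the amine. The closest known reactions are the iminium–enamine oxa-Michael/aldol condensation of salicylaldehydes with enals to 2H-chromene-3-carbaldehydes and the sulfa-Michael/aldol domino of α-mercapto ketones with enals to tetrahydrothiophenes; new here is an aliphatic α-ketol as the oxygen nucleophile combined with a ketone as the aldol acceptor. The 2,5-dihydrofuran closes at C3–C4 by a 5-exo-trig (enolexo) aldol addition, O1–C2 having been formed intermolecularly. C2, the only stereocentre that is kept, is controlled by the catalyst: its CPh2OSiMe3 group covers one face of the iminium ion, oxygen adds to the other and (2S)-12 should result, while C3 and C4 of 11 become trigonal on dehydration. The step needs face selectivity at C2 under a reversible, thermodynamically weak oxa-Michael addition and a single aldol direction: the intramolecular aldol and the irreversible dehydration to a conjugated enal drain the adduct formed on the open face, and in 8 the thioketal carbon bears no hydrogen and carries two sulfur atoms, so the ketone cannot enolise toward C7', does not dimerise and is inductively activated as the acceptor.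

Step 6
Reactants: 12 (2S)-2-(3,4-dimethoxyphenyl)-4-[2-(3,4,5-trimethoxyphenyl)-1,3-dithian-2-yl]-2,5-dihydrofuran-3-carbaldehyde
Product: 13 {(2S)-2-(3,4-dimethoxyphenyl)-4-[2-(3,4,5-trimethoxyphenyl)-1,3-dithian-2-yl]-2,5-dihydrofuran-3-yl}methanol
Conditions: NaBH4, CeCl3·7H2O, MeOH, −40 to 0 °C
Reagents that add atoms: none
Why: Luche reduction, in which CeCl3-assisted NaBH4 reduces the conjugated aldehyde 1,2 only, so the tetrasubstituted C3=C4 bond stays in place and C3 remains trigonal for step 9.

Step 7
Reactants: 13 {(2S)-2-(3,4-dimethoxyphenyl)-4-[2-(3,4,5-trimethoxyphenyl)-1,3-dithian-2-yl]-2,5-dihydrofuran-3-yl}methanol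
Product: 14 tert-butyl({(2S)-2-(3,4-dimethoxyphenyl)-4-[2-(3,4,5-trimethoxyphenyl)-1,3-dithian-2-yl]-2,5-dihydrofuran-3-yl}methoxy)dimethylsilane
Conditions: TBSCl, imidazole, DMF, rt
Reagents that add atoms: tert-butyldimethylsilyl chloride, CC(C)(C)[Si](C)(C)Cl
Why: Standard silylation of a primary allylic alcohol, which later keeps the hydroxyl from adding to the unmasked C7' ketone (hemiketal formation and dehydration to a fused furan).

Step 8
Reactants: 14 tert-butyl({(2S)-2-(3,4-dimethoxyphenyl)-4-[2-(3,4,5-trimethoxyphenyl)-1,3-dithian-2-yl]-2,5-dihydrofuran-3-yl}methoxy)dimethylsilane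
Product: 15 (2S)-3-{[(tert-butyldimethylsilyl)oxy]methyl}-2-(3,4-dimethoxyphenyl)-4-(3,4,5-trimethoxybenzoyl)-2,5-dihydrofuran
Conditions: MeI, CaCO3, MeCN/H2O (9:1), 40 °C
Reagents that add atoms: water, O
Why: Alkylative thioketal hydrolysis, in which S-methylation makes sulfur a leaving group, the aryl- and alkenyl-stabilised thionium ion is trapped by water, and CaCO3 keeps the medium near neutral so that C2–H, now γ to the enone carbonyl, is not removed.

Step 9
Reactants: 15 (2S)-3-{[(tert-butyldimethylsilyl)oxy]methyl}-2-(3,4-dimethoxyphenyl)-4-(3,4,5-trimethoxybenzoyl)-2,5-dihydrofuran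
Product: 17 (2R,3R,4S)-3-{[(tert-butyldimethylsilyl)oxy]methyl}-2-(3,4-dimethoxyphenyl)-4-(3,4,5-trimethoxybenzoyl)oxolane, via all-cis ketone 16 (not isolated)
Conditions: [(Ph3P)CuH]6, H2O, degassed toluene, rt; filtration through silica; then DBU, toluene, 40 °C
Reagents that add atoms: none
Why: Copper hydride conjugate reduction (Stryker's reagent) delivers hydride to the enone β-carbon C3 on the face opposite the C2 aryl group, which fixes CH2OTBS cis to the aryl group (3R); protonation of the enolate should give mainly the all-cis ketone 16, and DBU then equilibrates the only enolisable centre C4 to the isomer with the aroyl group trans to CH2OTBS (4S), the C5–O1 bond lying near the enolate plane so that β-elimination is stereoelectronically disfavoured.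

Step 10
Reactants: 17 (2R,3R,4S)-3-{[(tert-butyldimethylsilyl)oxy]methyl}-2-(3,4-dimethoxyphenyl)-4-(3,4,5-trimethoxybenzoyl)oxolane
Product: 18 (2R,3R,4S)-2-(3,4-dimethoxyphenyl)-3-(hydroxymethyl)-4-(3,4,5-trimethoxybenzoyl)oxolane
Conditions: HF·pyridine, pyridine, THF, 0 °C to rt
Reagents that add atoms: none
Why: Buffered fluoride desilylation removes the primary TBS ether without enolising C4 or ionising the benzylic C2–O1 bond and should give the target.

**Compound list**

1 | 3,4,5-trimethoxybenzaldehyde | COc1cc(C=O)cc(OC)c1OC | starting material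
2 | propane-1,3-dithiol | SCCCS | starting material
3 | 2-(3,4,5-trimethoxyphenyl)-1,3-dithiane | COc1cc(C2SCCCS2)cc(OC)c1OC | intermediate
4 | (tert-butyldimethylsilyloxy)acetaldehyde | CC(C)(C)[Si](C)(C)OCC=O | starting material
5 | 2-lithio-2-(3,4,5-trimethoxyphenyl)-1,3-dithiane | [Li]C1(c2cc(OC)c(OC)c(OC)c2)SCCCS1 | intermediate (not isolated)
6 | 2-[(tert-butyldimethylsilyl)oxy]-1-[2-(3,4,5-trimethoxyphenyl)-1,3-dithian-2-yl]ethan-1-ol (racemic) | COc1cc(C2(C(O)CO[Si](C)(C)C(C)(C)C)SCCCS2)cc(OC)c1OC | intermediate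
7 | 2-[(tert-butyldimethylsilyl)oxy]-1-[2-(3,4,5-trimethoxyphenyl)-1,3-dithian-2-yl]ethan-1-one | COc1cc(C2(C(=O)CO[Si](C)(C)C(C)(C)C)SCCCS2)cc(OC)c1OC | intermediate
8 | 2-hydroxy-1-[2-(3,4,5-trimethoxyphenyl)-1,3-dithian-2-yl]ethan-1-one | COc1cc(C2(C(=O)CO)SCCCS2)cc(OC)c1OC | intermediate
9 | (E)-3-(3,4-dimethoxyphenyl)prop-2-enal | COc1ccc(/C=C/C=O)cc1OC | starting material
10 | (3R)-3-(3,4-dimethoxyphenyl)-3-{2-oxo-2-[2-(3,4,5-trimethoxyphenyl)-1,3-dithian-2-yl]ethoxy}propanal | COc1ccc([C@@H](CC=O)OCC(=O)C2(c3cc(OC)c(OC)c(OC)c3)SCCCS2)cc1OC | intermediate (not isolated)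
11 | (2R)-2-(3,4-dimethoxyphenyl)-4-hydroxy-4-[2-(3,4,5-trimethoxyphenyl)-1,3-dithian-2-yl]oxolane-3-carbaldehyde (C3 and C4 not assigned) | COc1ccc([C@@H]2OCC(O)(C3(c4cc(OC)c(OC)c(OC)c4)SCCCS3)C2C=O)cc1OC | intermediate (not isolated)
12 | (2S)-2-(3,4-dimethoxyphenyl)-4-[2-(3,4,5-trimethoxyphenyl)-1,3-dithian-2-yl]-2,5-dihydrofuran-3-carbaldehyde | COc1ccc([C@@H]2OCC(C3(c4cc(OC)c(OC)c(OC)c4)SCCCS3)=C2C=O)cc1OC | intermediate
13 | {(2S)-2-(3,4-dimethoxyphenyl)-4-[2-(3,4,5-trimethoxyphenyl)-1,3-dithian-2-yl]-2,5-dihydrofuran-3-yl}methanol | COc1ccc([C@@H]2OCC(C3(c4cc(OC)c(OC)c(OC)c4)SCCCS3)=C2CO)cc1OC | intermediate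
14 | tert-butyl({(2S)-2-(3,4-dimethoxyphenyl)-4-[2-(3,4,5-trimethoxyphenyl)-1,3-dithian-2-yl]-2,5-dihydrofuran-3-yl}methoxy)dimethylsilane | COc1ccc([C@@H]2OCC(C3(c4cc(OC)c(OC)c(OC)c4)SCCCS3)=C2CO[Si](C)(C)C(C)(C)C)cc1OC | intermediate
15 | (2S)-3-{[(tert-butyldimethylsilyl)oxy]methyl}-2-(3,4-dimethoxyphenyl)-4-(3,4,5-trimethoxybenzoyl)-2,5-dihydrofuran | COc1ccc([C@@H]2OCC(C(=O)c3cc(OC)c(OC)c(OC)c3)=C2CO[Si](C)(C)C(C)(C)C)cc1OC | intermediate
16 | (2R,3R,4R)-3-{[(tert-butyldimethylsilyl)oxy]methyl}-2-(3,4-dimethoxyphenyl)-4-(3,4,5-trimethoxybenzoyl)oxolane (aryl, CH2OTBS and aroyl all cis) | COc1ccc([C@@H]2OC[C@H](C(=O)c3cc(OC)c(OC)c(OC)c3)[C@@H]2CO[Si](C)(C)C(C)(C)C)cc1OC | intermediate (not isolated)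
17 | (2R,3R,4S)-3-{[(tert-butyldimethylsilyl)oxy]methyl}-2-(3,4-dimethoxyphenyl)-4-(3,4,5-trimethoxybenzoyl)oxolane (aryl and CH2OTBS cis, aroyl trans to both) | COc1ccc([C@@H]2OC[C@@H](C(=O)c3cc(OC)c(OC)c(OC)c3)[C@@H]2CO[Si](C)(C)C(C)(C)C)cc1OC | intermediate
18 | (2R,3R,4S)-2-(3,4-dimethoxyphenyl)-3-(hydroxymethyl)-4-(3,4,5-trimethoxybenzoyl)oxolane, also named [(3S,4R,5R)-5-(3,4-dimethoxyphenyl)-4-(hydroxymethyl)oxolan-3-yl](3,4,5-trimethoxyphenyl)methanone | COc1ccc([C@@H]2OC[C@@H](C(=O)c3cc(OC)c(OC)c(OC)c3)[C@@H]2CO)cc1OC | target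

**Step count and risks**

Total steps: 10. Longest linear sequence: 10 steps (1 → 3 → 6 → 7 → 8 → 12 → 13 → 14 → 15 → 17 → 18); 2, 4 and 9 are purchased.

Steps most likely to fail:

Step 5. Reversal of the oxa-Michael addition may outrun aldol closure onto the crowded ketone, so that the partners are returned, and the reversible addition may erode face selectivity at C2. The fallback uses known reactions only, sets out from dithiane 3 and comes back at keto aldehyde 10 and then at 12. Purchased 3,4-dimethoxybenzaldehyde is allylated with the B-allyldiisopinocampheylborane enantiomer that adds to the Re face of aryl aldehydes (Brown allylation) to give (1R)-1-(3,4-dimethoxyphenyl)but-3-en-1-ol F1. Williamson etherification of its sodium alkoxide (NaH, THF) with 2-bromo-N-methoxy-N-methylacetamide gives 2-{[(1R)-1-(3,4-dimethoxyphenyl)but-3-en-1-yl]oxy}-N-methoxy-N-methylacetamide F2. Lithio-dithiane 5, made from 3 as in step 2, acylates this Weinreb amide to 2-{[(1R)-1-(3,4-dimethoxyphenyl)but-3-en-1-yl]oxy}-1-[2-(3,4,5-trimethoxyphenyl)-1,3-dithian-2-yl]ethan-1-one F3. Dihydroxylation of the terminal alkene (OsO4 cat., N-methylmorpholine N-oxide) gives 2-{[(1R)-1-(3,4-dimethoxyphenyl)-3,4-dihydroxybutyl]oxy}-1-[2-(3,4,5-trimethoxyphenyl)-1,3-dithian-2-yl]ethan-1-one F4, and glycol cleavage with Pb(OAc)4 gives 10. The crude keto aldehyde is closed to 12 by amine-catalysed intramolecular aldol condensation with the same (R)-prolinol silyl ether and acid, so that any retro-addition re-adds in the matched sense.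

Step 9. Hydride transfer to the fully substituted β-carbon C3 may be too slow, which would let 1,2-reduction of the aryl ketone or migration of the double bond toward C2 compete, or the face preference may be incomplete. The fallback sets out from 15 and comes back at 16: a hydrogen-atom-transfer conjugate reduction with Mn(dpm)3 (dpm = 2,2,6,6-tetramethylheptane-3,5-dionate; catalytic), PhSiH3 and i-PrOH at rt. This radical pathway puts a hydrogen atom on C3 from the face away from the aryl group, and the C4 radical is reduced and protonated; DBU equilibration as in step 9 then gives 17. No compound outside the list arises (F0).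

Step 8. S-methylation at the crowded thioketal may be sluggish, and forcing it may cause ionisation of the C2–O1 bond or migration of the double bond into conjugation with the C2 aryl group. The fallback sets out from 14 and comes back at 15 by a two-stage oxidative route. NaIO4 (1 equiv) in MeOH/H2O at 0 °C gives tert-butyl({(2S)-2-(3,4-dimethoxyphenyl)-4-[1-oxido-2-(3,4,5-trimethoxyphenyl)-1,3-dithian-2-yl]-2,5-dihydrofuran-3-yl}methoxy)dimethylsilane F5 as a mixture of sulfoxide diastereomers. Activation with (CF3CO)2O and 2,6-lutidine in MeCN at −40 °C, followed by aqueous NaHCO3, expels the acylated sulfur with help from the second sulfur atom (Pummerer-type fragmentation), and the thionium ion is hydrolysed to 15.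

**Further compounds**

F1 | step 5 | (1R)-1-(3,4-dimethoxyphenyl)but-3-en-1-ol | COc1ccc([C@@H](CC=C)O)cc1OC
F2 | step 5 | 2-{[(1R)-1-(3,4-dimethoxyphenyl)but-3-en-1-yl]oxy}-N-methoxy-N-methylacetamide | COc1ccc([C@@H](CC=C)OCC(=O)N(C)OC)cc1OC
F3 | step 5 | 2-{[(1R)-1-(3,4-dimethoxyphenyl)but-3-en-1-yl]oxy}-1-[2-(3,4,5-trimethoxyphenyl)-1,3-dithian-2-yl]ethan-1-one | COc1ccc([C@@H](CC=C)OCC(=O)C2(c3cc(OC)c(OC)c(OC)c3)SCCCS2)cc1OC
F4 | step 5 | 2-{[(1R)-1-(3,4-dimethoxyphenyl)-3,4-dihydroxybutyl]oxy}-1-[2-(3,4,5-trimethoxyphenyl)-1,3-dithian-2-yl]ethan-1-one (carbinol centre of the diol mixed) | COc1ccc([C@@H](CC(O)CO)OCC(=O)C2(c3cc(OC)c(OC)c(OC)c3)SCCCS2)cc1OC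
F0 | step 9 | none | none
F5 | step 8 | tert-butyl({(2S)-2-(3,4-dimethoxyphenyl)-4-[1-oxido-2-(3,4,5-trimethoxyphenyl)-1,3-dithian-2-yl]-2,5-dihydrofuran-3-yl}methoxy)dimethylsilane (sulfoxide diastereomers) | COc1ccc([C@@H]2OCC(C3(c4cc(OC)c(OC)c(OC)c4)S(=O)CCCS3)=C2CO[Si](C)(C)C(C)(C)C)cc1OC
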